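Start from a one-step world, in which each Z turns Q into J at a steady pace, so that J, as a fraction of the Q charged, is the loading of Z times the pace times the time; call this bench rule of thumb the straight-line yield Y, and read the pace off the last reading of each run.

| flask | Q | L | Z | remark | time |
|---|---|---|---|---|---|
| epsilon | 0.092 M | 1 equiv | 0.062 mol% | run made earlier |  |
| gamma | 0.092 M | 7.5 equiv | 0.062 mol% | run made earlier |  |
| beta | 0.065 M | 3 equiv | 0.062 mol% | run made earlier |  |
| dusk | 0.030 M | 0.750 equiv | 0.015 mol% |  | 12 min |
| summer | 0.092 M | 3.00 equiv | 0.062 mol% |  | 12 min |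
| noon | 0.060 M | 3.00 equiv | 0.03 mol% |  | 12 min |
| dawn | 0.092 M | 2.00 equiv | 0.2 mol% |  | 12 min |
| winter | 0.092 M | 3.00 equiv | 0.04 mol% |  | 12 min |
| spring | 0.092 M | 6.00 equiv | 0.04 mol% |  | 12 min |

| run | time / min | J / % | Q / % |
|---|---|---|---|
| epsilon | 1.33 | 2.9 | 97.3 |
| epsilon | 2.50 | 4.6 | 95.1 |
| epsilon | 4.00 | 7.4 | 92.8 |
| epsilon | 5.00 | 9.4 | 91.4 |
| epsilon | 6.00 | 10.8 | 90.6 |
| gamma | 1.33 | 8.0 | 90.6 |
| gamma | 2.50 | 13.6 | 85.0 |
| gamma | 4.00 | 21.5 | 78.3 |
| gamma | 5.00 | 25.9 | 74.8 |
| gamma | 6.00 | 29.1 | 70.5 |
| beta | 0.500 | 2.0 | 98.2 |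
| beta | 1.50 | 4.7 | 95.0 |
| beta | 3.00 | 10.2 | 90.9 |
| beta | 4.00 | 12.5 | 88.1 |
| beta | 6.00 | 16.8 | 83.8 |

(scatter of a reading: 0.5 percentage points)



- the flasks put in order of amount of J, in percent of the Q charged, best first, at 12 min (dusk / summer / noon / dawn / winter / spring)
- the amount of J, in percent of the Q charged of the flask you put first, at 12 min
- the amount of J, in percent of the Q charged of the flask you put last, at 12 min

Take the epsilon run, where 10.8% of J at 6.00 min on 0.062 mol% of Z gives each Z a pace of 29.0 min⁻¹, and the gamma run, which gives 78.2 min⁻¹, so the pace climbs less steeply than the 7.5 equiv of L against 1 equiv would suggest. Split the minutes per turnover, therefore, into a fixed part and a part that shrinks as L grows, and solve these two runs for the fixed part, 0.00945 min, and for the L wait, the shrinking part multiplied by the L present, 0.138 M·s. Test it on the beta run, which took no part in this: it predicts 47.1 min⁻¹, and the last reading gives 45.2 min⁻¹.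

Reckon dusk with it, and Y comes to 1.61%, which at one L per J takes 2.15% of the 0.750 equiv of L charged in dusk, so trust the straight line there. Reckon dawn, and Y comes to 109%, more than the Q charged, which is the border of the rule. For dawn, let the pace fall with the L left, one L per J, pseudo-first-order in L; integrating gives J as the equivalents of L times one minus the exponential of minus Y over those equivalents, and my figure is 84.2%.

The forecast differs from this: it gives dawn > summer > spring > winter > noon > dusk, with 68% for dawn, below my figure, and 2.3% for dusk, above mine, remarking “Curvature looks like first order in Q, or possibly some catalyst decay.”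

The flasks give dawn > summer > spring > winter > noon > dusk, with 74.1% in dawn and 1.49% in dusk.

    Q + X ⇌ D (K = 920 M⁻¹, k = 4600 M⁻¹ min⁻¹)
    D → G (k = 370 min⁻¹)
    2 L → E (k = 0.300 M⁻¹ min⁻¹)
    L + Z → X (k = 440 M⁻¹ min⁻¹)
    G → Z + J (k = 5400 min⁻¹)

Watch L when repeating dawn: one L per J would leave 63.0% of its charge at 12.0 min, yet 24.3% stands there, beside 0.0356 M of E. Put the L wait on the neighbour, dawn with Q at 0.023 M and the same equivalents and loading: Y comes to 40.4%, and the closed form gives 36.6%, while that flask holds 63.1% of its L and gives 31.3% of J.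

All runs are simulated with made-up constants; scatter was added.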